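## The problem

Compound 22 is a flavonol whose ring B is joined to C2 through a carbon (C1') with both ortho positions occupied. C2' is part of a fused 2,2-dimethyl-2H-pyran whose oxygen sits on C3', and C6' carries a quaternary 2-methylbut-3-en-2-yl group. Classical flavone closures end with a nucleophile attacking the C2 carbonyl carbon, which here is buried between these two groups; a late union at C2–C1' would be crowded for the same reason. There is no stereocentre in 22, so the difficulty is purely positional. Three isoprenoid units must be set in three forms: a prenyl group on C8 and not C6, a pyran annulated on C2'–C3' and not C3'–C4', and a reverse prenyl group at C6', which is ortho to no ring B oxygen and so cannot come from an ortho-Claisen shift. The chromene double bond, the prenyl group next to the 7-hydroxyl (which closes to a chroman in strong acid), the terminal vinyl group and the electron-rich polyphenol exclude hydrogenolysis, electrophilic oxidants and hot mineral acid late in the route. The handle is O1: it links C2 to C8a, and C8a is ortho to the C4 carbonyl and meta to both O5 and O7, so a halide there is activated and not deactivated by the ring A oxygens. If O1 is supplied as the oxygen of the ring B ketone, ring C can be closed at C8a and C2 is never the electrophile.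

## Retrosynthesis

**22 ⇒ 21.** The last cut removes the three methoxymethyl ethers on O3, O7 and O4' of 21. Benzyl ethers would need hydrogenolysis, methyl ethers a boron halide, and silyl ethers would not survive carbonate in hot DMF. Methoxymethyl ethers tolerate every reagent of the route and should fall in warm dilute methanolic HCl. The forward step must spare the chromene and the prenyl/7-hydroxyl pair.

**21 ⇒ 19.** The C8–CH2 bond of the prenyl group is cut and the allyl unit is returned to O5, giving prenyl ether 19. Direct C-prenylation of ring A would give C6/C8/O mixtures. Carrying a C-prenyl group from the start would put a substituent next to the halide at C8a. The prenyl ether also serves as the protecting group of O5 through the earlier steps, so no selective unmasking of O5 beside O3 (both flank the C4 carbonyl) is needed. The forward reaction has to carry the allyl unit past C6 on to C8.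

**19 ⇒ 18.** The O1–C8a bond is cut, giving bromo diketone 18. This is the central simplification: ring C is opened to an acyclic 2-alkoxy-1,3-diketone, and the oxygen that becomes O1 is the carbonyl oxygen next to ring B. The neighbouring cut at O1–C2 would require attack on the shielded carbon under dehydrating acid. The forward reaction asks only that an enolate oxygen displace an activated aryl bromide in a six-membered closure.

**18 ⇒ 17 ⇒ 10 + 16.** The C3–C4 bond is cut through aldol adduct 17 to ketone 10 and aldehyde 16. Aldol addition followed by oxidation is preferred to direct acylation of the enolate, which risks O-acylation and needs a doubly ortho-substituted acyl donor. The ketone is placed on the ring B side, so its crowded carbonyl only has to be deprotonated at the alpha carbon and the new bond forms at the aldehyde of 16. The reverse pairing would send a bulky enolate into a doubly ortho-substituted ring B aldehyde.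

**10 ⇒ 8 + 9, and 8 ⇒ 7 ⇒ 6.** The bond from C6' to the quaternary carbon is cut to aryl bromide 8 and prenylboronate 9, to be joined with allylic transposition. The alternative (enolate arylation, reduction, olefination) costs three or more steps. The coupling is placed at the ketone stage because aldehyde 6 would be allylborated by 9. Ketone 8 is traced through alcohol 7 to aldehyde 6 by cutting the C2–C3 bond. The one-carbon nucleophile brings O3 already protected, so no oxidation at C3 is needed later, when alkenes are present.

**6 ⇒ 4 ⇒ 2 + 3, and 2 ⇒ 1.** The pyran is opened to aryl propargyl ether 4, made from phenol 2 and chloride 3. In 4 the ether oxygen has one free ortho carbon only, because the other carries the protected O4, so the annulation can only occur at the correct position. Phenol 2 comes from 1 by protection of the more acidic hydroxyl, para to the formyl group. Aldehyde 1 marks every position of ring B: the formyl carbon becomes C2 of the flavonol, the bromine marks C6', and the two hydroxyls become O3' and O4'.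

**16 ⇒ 14 + 15, 14 ⇒ 13 ⇒ 11.** Ring A aldehyde 16 is the prenyl ether (from bromide 15) of salicylaldehyde 14. Phenol 14 comes from dihydroxy aldehyde 13 by protection of the hydroxyl that is not hydrogen-bonded, and 13 by formylation of symmetrical 5-bromoresorcinol 11. The bromine of 11 ends as the leaving group on C8a. Formylation para to one hydroxyl and ortho to the other places the aldehyde between bromine and oxygen, as needed.

## Roads not taken

**Alternative 1:** Ring B itself is taken apart at C1'–C2' and C5'–C6'. In the forward direction the alkyne of 2-alkynylchromone A1 adds thermally across the 2-pyranone diene of pyranopyranone A2. The bridged adduct loses carbon dioxide to give A3, the tetrakis(methoxymethyl) ether of 22.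
- Merits: it is the most convergent plan. The C2–C1' bond exists as an alkyne–chromone bond before ring B exists, so crowding never matters. All three isoprenoid units are in place, and only one deprotection follows A3, one step fewer after the key step than in the chosen plan.
- Weak points: the alkyne of A1 is unsymmetrical, and the two alkoxy groups of A2 polarise the diene termini in opposite senses. Only the steric preference of the quaternary end for the unsubstituted terminus of A2 would decide the orientation, and the wrong isomer would appear late. An internal alkyne with a tertiary substituent needs temperatures well above 150 °C, where the 2H-pyran of A2 can open by retro-electrocyclisation. A1 already needs an 8-prenylated chromone and an alkynylation at C2, and A2 a 5-oxygenated 4-hydroxypyranone, so the overall count is not clearly lower.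
- Comparison: the chosen plan sets against the shorter endgame that every position of ring B is bought with 1 or fixed by a blocked position, and that its closure has a single geometric outcome.

**Alternative 2:** The C2–C1' bond is cut, with an ester tether from a carboxyl on C2' to O3. In the forward step zerovalent palladium (from Pd(OAc)2 and tricyclohexylphosphine) inserts into the C1'–OTf bond of ester A4. Pivalate-assisted metalation of the chromone C2–H and reductive elimination then give lactone A5.
- Merits: it faces the hindered bond directly and makes its formation intramolecular. C2–H arylation of chromones is a known reaction class, and ring A can be finished, prenyl group included, before the union.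
- Weak points: oxidative addition must occur at a triflate flanked by the ester and the quaternary group. In A5 the C2' carbon is a carboxyl carbon, so it must still be reduced, extended by three carbons and closed onto O3'. O3' must be freed beside O4' and O3 reprotected, which means five or more steps on the most advanced intermediate. The hexasubstituted benzoate of A4 needs a long synthesis of its own. The prenyl alkene also lies within reach of an arylpalladium species.
- Comparison: this road is stronger in how directly it solves the crowded bond. The chosen plan never has to make that bond, because it is the ring–formyl bond of 1, and it ends two steps after ring closure.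

**Alternative 3:** The C8 prenyl bond and the pyran ring are cut together, back to bis-ether A6 (prenyl on O5, 2-methylbut-3-yn-2-yl on O3'). Heating with Eu(fod)3 (europium tris(6,6,7,7,8,8,8-heptafluoro-2,2-dimethyloctane-3,5-dionate)) should move the prenyl group from O5 by way of C6 to C8 and convert the propargyl ether into the pyran. The product A7 is the same compound as 21.
- Merits: one operation does the work of steps 3 and 13. Ring B keeps a single ortho substituent until the end, so ring C of A6 could be closed by ordinary means. The pyran position is forced because C4' is blocked. In step count and in ease of ring C closure this road is at least as good as the chosen one.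
- Weak points: the two shifts do not share conditions. Europium chelation by the C4 carbonyl and O5 accelerates only the prenyl shift. The propargyl ether has no such chelate and needs about 150 °C, where the uncatalysed ortho-Claisen shift of the O5 prenyl group (stopping at C6) competes. The propargyl shift must also deliver carbon to C2', next to the chromone-bearing carbon, as the last carbon–carbon bond formed on the complete flavonol, so a failure cannot be repaired.
- Comparison: the chosen plan pays with the crowded compounds 10 and 18. In return it closes the pyran at step 3 on a fourteen-carbon aldehyde, where a failure costs little, and it reaches the same compound 21.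

Key step: step 12

## Route

Remark on the chemistry: 22 has no stereocentre; the stereocentres that appear in 7, 17, 18 and 20 are transient, and these compounds are carried as racemates or diastereomer mixtures.

Step 1
Reactants: 1 2-bromo-4,5-dihydroxybenzaldehyde
Product: 2 2-bromo-5-hydroxy-4-(methoxymethoxy)benzaldehyde
Conditions: MOMCl (1.05 equiv), K2CO3 (1.1 equiv), acetone, 0 °C to rt
Reagents that add atoms: chloromethyl methyl ether (MOMCl), COCCl
Why: The 4-hydroxyl is para to the formyl group and the more acidic phenol, so with one equivalent of weak base its phenoxide should be alkylated selectively (regioselective O-alkylation as known for protocatechualdehydes), leaving O5 free for the pyran.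

Step 2
Reactants: 2 2-bromo-5-hydroxy-4-(methoxymethoxy)benzaldehyde; 3 3-chloro-3-methylbut-1-yne
Product: 4 2-bromo-4-(methoxymethoxy)-5-[(2-methylbut-3-yn-2-yl)oxy]benzaldehyde
Conditions: CuCl2·2H2O (cat.), DBU, MeCN, 0 °C
Reagents that add atoms: none
Why: Copper-catalysed O-propargylation of phenols with tertiary propargylic chlorides is a standard entry to aryl 1,1-dimethylpropargyl ethers and works best with electron-poor phenols such as 2.

Step 3
Reactants: 4 2-bromo-4-(methoxymethoxy)-5-[(2-methylbut-3-yn-2-yl)oxy]benzaldehyde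
Product: 6 6-bromo-8-(methoxymethoxy)-2,2-dimethyl-2H-chromene-5-carbaldehyde, via ortho-allenylphenol 5 (not isolated)
Conditions: N,N-diethylaniline, 180 °C
Reagents that add atoms: none
Why: Aromatic propargyl Claisen rearrangement gives ortho-allenylphenol 5, which closes to the 2H-chromene by 1,5-hydrogen shift and 6π oxa-electrocyclisation; the only free ortho carbon is the one next to the formyl group, so the pyran can form in one orientation only.

Step 4
Reactants: 6 6-bromo-8-(methoxymethoxy)-2,2-dimethyl-2H-chromene-5-carbaldehyde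
Product: 7 1-[6-bromo-8-(methoxymethoxy)-2,2-dimethyl-2H-chromen-5-yl]-2-(methoxymethoxy)ethan-1-ol (racemic)
Conditions: Bu3SnCH2OMOM, n-BuLi, THF, −78 °C; then 6, −78 °C; aq NH4Cl
Reagents that add atoms: tributyl[(methoxymethoxy)methyl]stannane, CCCC[Sn](CCCC)(CCCC)COCOC
Why: Tin–lithium exchange gives (methoxymethoxy)methyllithium, a small alkoxymethyl anion that should add to the hindered aldehyde at −78 °C faster than it exchanges with the aryl bromide; the carbinol centre is formed as a racemate and removed in step 5.

Step 5
Reactants: 7 1-[6-bromo-8-(methoxymethoxy)-2,2-dimethyl-2H-chromen-5-yl]-2-(methoxymethoxy)ethan-1-ol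
Product: 8 1-[6-bromo-8-(methoxymethoxy)-2,2-dimethyl-2H-chromen-5-yl]-2-(methoxymethoxy)ethan-1-one
Conditions: Dess–Martin periodinane, CH2Cl2, 0 °C to rt
Reagents that add atoms: none
Why: Dess–Martin oxidation of a secondary benzylic alcohol is mild and should leave the chromene alkene, the aryl bromide and the acetal ethers untouched.

Step 6
Reactants: 8 1-[6-bromo-8-(methoxymethoxy)-2,2-dimethyl-2H-chromen-5-yl]-2-(methoxymethoxy)ethan-1-one; 9 4,4,5,5-tetramethyl-2-(3-methylbut-2-en-1-yl)-1,3,2-dioxaborolane (prenylboronic acid pinacol ester)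
Product: 10 2-(methoxymethoxy)-1-[8-(methoxymethoxy)-2,2-dimethyl-6-(2-methylbut-3-en-2-yl)-2H-chromen-5-yl]ethan-1-one
Conditions: Pd(OAc)2 (5 mol %), bulky biaryl monophosphine ligand of the γ-selective type (10 mol %), K3PO4 (aq), THF, 40 °C
Reagents that add atoms: none
Why: Ligand-controlled γ-selective Suzuki–Miyaura allyl–aryl coupling: transmetalation with allylic transposition places palladium on the tertiary carbon and fast reductive elimination should give the 1,1-dimethylallyl arene; the ortho acyl group assists oxidative addition, and the ketone, unlike aldehyde 6, is inert to allylboration by 9.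

Step 7
Reactants: 11 5-bromobenzene-1,3-diol (5-bromoresorcinol)
Product: 13 2-bromo-4,6-dihydroxybenzaldehyde, via aryl iminium chloride 12 (not isolated)
Conditions: POCl3, DMF, MeCN, 0 °C to rt; then H2O, 50 °C
Reagents that add atoms: N,N-dimethylformamide, CN(C)C=O; water, O
Why: Vilsmeier–Haack formylation of a resorcinol goes para to one hydroxyl and ortho to the other (two equivalent sites in 11) and not between the hydroxyls, as with resorcinol and orcinol; hydrolysis of iminium salt 12 releases the aldehyde.

Step 8
Reactants: 13 2-bromo-4,6-dihydroxybenzaldehyde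
Product: 14 2-bromo-6-hydroxy-4-(methoxymethoxy)benzaldehyde
Conditions: MOMCl (1.1 equiv), i-Pr2NEt, CH2Cl2, 0 °C
Reagents that add atoms: chloromethyl methyl ether (MOMCl), COCCl
Why: The ortho hydroxyl is hydrogen-bonded to the formyl group and poorly nucleophilic, so O-alkylation should occur at the para hydroxyl, as in the standard monoprotection of 2,4-dihydroxybenzaldehydes.

Step 9
Reactants: 14 2-bromo-6-hydroxy-4-(methoxymethoxy)benzaldehyde; 15 1-bromo-3-methylbut-2-ene (prenyl bromide)
Product: 16 2-bromo-4-(methoxymethoxy)-6-[(3-methylbut-2-en-1-yl)oxy]benzaldehyde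
Conditions: K2CO3, DMF, rt
Reagents that add atoms: none
Why: Williamson etherification of the remaining phenol; the prenyl ether serves as the protecting group of the future O5 and as the source of the C8 prenyl group in step 13.

Step 10
Reactants: 10 2-(methoxymethoxy)-1-[8-(methoxymethoxy)-2,2-dimethyl-6-(2-methylbut-3-en-2-yl)-2H-chromen-5-yl]ethan-1-one; 16 2-bromo-4-(methoxymethoxy)-6-[(3-methylbut-2-en-1-yl)oxy]benzaldehyde
Product: 17 3-{2-bromo-4-(methoxymethoxy)-6-[(3-methylbut-2-en-1-yl)oxy]phenyl}-3-hydroxy-2-(methoxymethoxy)-1-[8-(methoxymethoxy)-2,2-dimethyl-6-(2-methylbut-3-en-2-yl)-2H-chromen-5-yl]propan-1-one (racemic diastereomer mixture)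
Conditions: LiN(SiMe3)2, THF, −78 °C; then 16, −78 °C; AcOH quench at −78 °C
Reagents that add atoms: none
Why: Aldol addition of the chelated lithium enolate of the α-alkoxy ketone to a non-enolisable aldehyde; the crowded carbonyl of 10 is only deprotonated, the new bond forms at the unhindered enolate carbon, and the cold acidic quench should prevent retro-aldol cleavage. Both new stereocentres are removed in steps 11 and 12, so no control is needed.

Step 11
Reactants: 17 3-{2-bromo-4-(methoxymethoxy)-6-[(3-methylbut-2-en-1-yl)oxy]phenyl}-3-hydroxy-2-(methoxymethoxy)-1-[8-(methoxymethoxy)-2,2-dimethyl-6-(2-methylbut-3-en-2-yl)-2H-chromen-5-yl]propan-1-one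
Product: 18 1-{2-bromo-4-(methoxymethoxy)-6-[(3-methylbut-2-en-1-yl)oxy]phenyl}-2-(methoxymethoxy)-3-[8-(methoxymethoxy)-2,2-dimethyl-6-(2-methylbut-3-en-2-yl)-2H-chromen-5-yl]propane-1,3-dione (enolisable; drawn as the diketone)
Conditions: Dess–Martin periodinane, CH2Cl2, 0 °C to rt
Reagents that add atoms: none
Why: Dess–Martin oxidation of β-hydroxy ketones to 1,3-diketones is well established and should tolerate the four alkenes and the acetal ethers.

Step 12
Reactants: 18 1-{2-bromo-4-(methoxymethoxy)-6-[(3-methylbut-2-en-1-yl)oxy]phenyl}-2-(methoxymethoxy)-3-[8-(methoxymethoxy)-2,2-dimethyl-6-(2-methylbut-3-en-2-yl)-2H-chromen-5-yl]propane-1,3-dione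
Product: 19 3,7-bis(methoxymethoxy)-2-[8-(methoxymethoxy)-2,2-dimethyl-6-(2-methylbut-3-en-2-yl)-2H-chromen-5-yl]-5-[(3-methylbut-2-en-1-yl)oxy]-4H-chromen-4-one
Conditions: CuI (10 mol %), 1,10-phenanthroline (20 mol %), Cs2CO3 (2 equiv), DMF, 80–90 °C, argon
Reagents that add atoms: none
Why: Cs2CO3 converts 18 into its enolate, and monovalent copper carrying 1,10-phenanthroline is taken up on the enolate oxygen of the ring B ketone. The C–Br bond on ring A, activated by the ortho carbonyl and not deactivated by the two meta alkoxy groups, should then add to copper, and reductive elimination from the aryl copper enolate forms O1–C8a and returns monovalent copper. The closest known reaction type is the Ullmann-type intramolecular O-arylation of 1-(2-haloaryl)-1,3-diketones to chromones and flavones; the 2-alkoxy group of 18 only makes the enolate tetrasubstituted. Ring C closes as a six-membered ring by ipso substitution at an aromatic sp2 carbon with the departing bromide outside the new ring (formally 6-exo-trig). No stereocentre is formed and the one at C2 of 18 is erased. The step needs O-arylation by the right oxygen, and geometry secures it: only the oxygen on the ring B carbonyl can reach C8a through a six-membered transition state, whereas the central carbon or the other oxygen would have to close four-membered rings. C2 is never attacked, so the two ortho groups of ring B do not hinder the closure, and the basic medium should leave the chromene, the vinyl group, the acetal ethers and the prenyl ether (well below the temperature of its thermal Claisen shift) untouched. A copper-free addition–elimination by the same enolate oxygen would give the same product and can only help.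

Step 13
Reactants: 19 3,7-bis(methoxymethoxy)-2-[8-(methoxymethoxy)-2,2-dimethyl-6-(2-methylbut-3-en-2-yl)-2H-chromen-5-yl]-5-[(3-methylbut-2-en-1-yl)oxy]-4H-chromen-4-one
Product: 21 5-hydroxy-3,7-bis(methoxymethoxy)-2-[8-(methoxymethoxy)-2,2-dimethyl-6-(2-methylbut-3-en-2-yl)-2H-chromen-5-yl]-8-(3-methylbut-2-en-1-yl)-4H-chromen-4-one, via C6 reverse-prenyl dienone 20 (not isolated)
Conditions: Eu(fod)3 [europium tris(6,6,7,7,8,8,8-heptafluoro-2,2-dimethyloctane-3,5-dionate)] (10 mol %), NaHCO3, PhCl, 85 °C
Reagents that add atoms: none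
Why: Europium bound to the C4 carbonyl and O5 accelerates the aromatic Claisen shift to C6 (dienone 20), and a Cope shift then carries the allyl unit to C8, where enolisation gives the chelated 5-hydroxy flavonol; this Claisen–Cope sequence is the established route from 5-O-prenyl to 8-C-prenyl flavonoids, and the double allylic inversion restores the linear prenyl group.

Step 14
Reactants: 21 5-hydroxy-3,7-bis(methoxymethoxy)-2-[8-(methoxymethoxy)-2,2-dimethyl-6-(2-methylbut-3-en-2-yl)-2H-chromen-5-yl]-8-(3-methylbut-2-en-1-yl)-4H-chromen-4-one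
Product: 22 3,5,7-trihydroxy-2-[8-hydroxy-2,2-dimethyl-6-(2-methylbut-3-en-2-yl)-2H-chromen-5-yl]-8-(3-methylbut-2-en-1-yl)-4H-chromen-4-one
Conditions: HCl (3 M aq), MeOH, 45 °C
Reagents that add atoms: none
Why: Acid-catalysed acetal exchange with methanol cleaves aryl and enol methoxymethyl ethers under conditions routinely used on prenylated and pyrano-fused flavonoids; dilute acid and moderate temperature are chosen to spare the chromene and the prenyl/7-hydroxyl pair.

## Compound list

1 | 2-bromo-4,5-dihydroxybenzaldehyde | O=Cc1cc(O)c(O)cc1Br | starting material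
2 | 2-bromo-5-hydroxy-4-(methoxymethoxy)benzaldehyde | O=Cc1cc(O)c(OCOC)cc1Br | intermediate
3 | 3-chloro-3-methylbut-1-yne | CC(C)(Cl)C#C | starting material
4 | 2-bromo-4-(methoxymethoxy)-5-[(2-methylbut-3-yn-2-yl)oxy]benzaldehyde | O=Cc1cc(OC(C)(C)C#C)c(OCOC)cc1Br | intermediate
5 | 6-bromo-3-hydroxy-4-(methoxymethoxy)-2-(3-methylbuta-1,2-dien-1-yl)benzaldehyde (ortho-allenylphenol, not isolated) | O=Cc1c(C=C=C(C)C)c(O)c(OCOC)cc1Br | intermediate
6 | 6-bromo-8-(methoxymethoxy)-2,2-dimethyl-2H-chromene-5-carbaldehyde | O=Cc1c(Br)cc(OCOC)c2OC(C)(C)C=Cc12 | intermediate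
7 | 1-[6-bromo-8-(methoxymethoxy)-2,2-dimethyl-2H-chromen-5-yl]-2-(methoxymethoxy)ethan-1-ol (racemic) | OC(COCOC)c1c(Br)cc(OCOC)c2OC(C)(C)C=Cc12 | intermediate
8 | 1-[6-bromo-8-(methoxymethoxy)-2,2-dimethyl-2H-chromen-5-yl]-2-(methoxymethoxy)ethan-1-one | O=C(COCOC)c1c(Br)cc(OCOC)c2OC(C)(C)C=Cc12 | intermediate
9 | 4,4,5,5-tetramethyl-2-(3-methylbut-2-en-1-yl)-1,3,2-dioxaborolane | CC(C)=CCB1OC(C)(C)C(C)(C)O1 | starting material
10 | 2-(methoxymethoxy)-1-[8-(methoxymethoxy)-2,2-dimethyl-6-(2-methylbut-3-en-2-yl)-2H-chromen-5-yl]ethan-1-one | O=C(COCOC)c1c(C(C)(C)C=C)cc(OCOC)c2OC(C)(C)C=Cc12 | intermediate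
11 | 5-bromobenzene-1,3-diol (5-bromoresorcinol) | Oc1cc(O)cc(Br)c1 | starting material
12 | [(2-bromo-4,6-dihydroxyphenyl)methylidene]dimethylazanium chloride (not isolated) | C[N+](C)=Cc1c(O)cc(O)cc1Br.[Cl-] | intermediate
13 | 2-bromo-4,6-dihydroxybenzaldehyde | O=Cc1c(O)cc(O)cc1Br | intermediate
14 | 2-bromo-6-hydroxy-4-(methoxymethoxy)benzaldehyde | O=Cc1c(O)cc(OCOC)cc1Br | intermediate
15 | 1-bromo-3-methylbut-2-ene (prenyl bromide) | CC(C)=CCBr | starting material
16 | 2-bromo-4-(methoxymethoxy)-6-[(3-methylbut-2-en-1-yl)oxy]benzaldehyde | O=Cc1c(OCC=C(C)C)cc(OCOC)cc1Br | intermediate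
17 | 3-{2-bromo-4-(methoxymethoxy)-6-[(3-methylbut-2-en-1-yl)oxy]phenyl}-3-hydroxy-2-(methoxymethoxy)-1-[8-(methoxymethoxy)-2,2-dimethyl-6-(2-methylbut-3-en-2-yl)-2H-chromen-5-yl]propan-1-one (racemic diastereomer mixture) | OC(c1c(Br)cc(OCOC)cc1OCC=C(C)C)C(OCOC)C(=O)c1c(C(C)(C)C=C)cc(OCOC)c2OC(C)(C)C=Cc12 | intermediate
18 | 1-{2-bromo-4-(methoxymethoxy)-6-[(3-methylbut-2-en-1-yl)oxy]phenyl}-2-(methoxymethoxy)-3-[8-(methoxymethoxy)-2,2-dimethyl-6-(2-methylbut-3-en-2-yl)-2H-chromen-5-yl]propane-1,3-dione (racemic, enolisable) | O=C(c1c(Br)cc(OCOC)cc1OCC=C(C)C)C(OCOC)C(=O)c1c(C(C)(C)C=C)cc(OCOC)c2OC(C)(C)C=Cc12 | intermediate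
19 | 3,7-bis(methoxymethoxy)-2-[8-(methoxymethoxy)-2,2-dimethyl-6-(2-methylbut-3-en-2-yl)-2H-chromen-5-yl]-5-[(3-methylbut-2-en-1-yl)oxy]-4H-chromen-4-one | C=CC(C)(C)c1cc(OCOC)c2c(c1-c1oc3cc(OCOC)cc(OCC=C(C)C)c3c(=O)c1OCOC)C=CC(C)(C)O2 | intermediate
20 | 3,7-bis(methoxymethoxy)-2-[8-(methoxymethoxy)-2,2-dimethyl-6-(2-methylbut-3-en-2-yl)-2H-chromen-5-yl]-6-(2-methylbut-3-en-2-yl)-6H-chromene-4,5-dione (racemic, not isolated) | C=CC(C)(C)C1C(=O)C2=C(C=C1OCOC)OC(=C(OCOC)C2=O)c1c(C(C)(C)C=C)cc(OCOC)c2OC(C)(C)C=Cc12 | intermediate
21 | 5-hydroxy-3,7-bis(methoxymethoxy)-2-[8-(methoxymethoxy)-2,2-dimethyl-6-(2-methylbut-3-en-2-yl)-2H-chromen-5-yl]-8-(3-methylbut-2-en-1-yl)-4H-chromen-4-one | C=CC(C)(C)c1cc(OCOC)c2c(c1-c1oc3c(CC=C(C)C)c(OCOC)cc(O)c3c(=O)c1OCOC)C=CC(C)(C)O2 | intermediate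
22 | 3,5,7-trihydroxy-2-[8-hydroxy-2,2-dimethyl-6-(2-methylbut-3-en-2-yl)-2H-chromen-5-yl]-8-(3-methylbut-2-en-1-yl)-4H-chromen-4-one | C=CC(C)(C)c1cc(O)c2c(c1-c1oc3c(CC=C(C)C)c(O)cc(O)c3c(=O)c1O)C=CC(C)(C)O2 | target

## Step count and risks

Total: 14 steps. Longest linear sequence: 11 steps (steps 1–6, then 10–14); the ring A branch (steps 7–9) joins at step 10.

**Step 12 (key step).** Copper may be held as a stable diketonate chelate in a geometry that cannot reach C8a. The crowded diketone may also undergo retro-Claisen cleavage by carbonate and adventitious water, or the bromide may be reduced instead of substituted. The fallback changes the mechanism to metal-free nucleophilic aromatic substitution on a fluoride at lower temperature.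
- It sets out from ketone 10 and comes back at 19.
- Purchased 5-fluorobenzene-1,3-diol F1 should be taken through the chemistry of steps 7–9.
- Vilsmeier–Haack formylation would give 2-fluoro-4,6-dihydroxybenzaldehyde F2.
- Para-selective protection would give 2-fluoro-6-hydroxy-4-(methoxymethoxy)benzaldehyde F3.
- Prenylation would give 2-fluoro-4-(methoxymethoxy)-6-[(3-methylbut-2-en-1-yl)oxy]benzaldehyde F4.
- Aldol addition of the lithium enolate of 10 to F4 would give the fluoro aldol adduct F5, and Dess–Martin oxidation the fluoro diketone F6.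
- F6 should close to 19 with K2CO3 in DMF between rt and 60 °C by addition–elimination of the enolate oxygen at the fluoride-bearing carbon.

**Step 6.** The tertiary allylpalladium intermediate may isomerise to the primary one before reductive elimination, which would give the linear prenyl arene. The ortho acyl group makes this likelier, and protodeboronation of 9 may outrun a slow coupling. The fallback builds the quaternary carbon by enolate arylation.
- It sets out from alcohol 7 and comes back at 10.
- Silylation (t-BuMe2SiCl, imidazole) would give the silyl ether of 7 F7.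
- Palladium-catalysed α-arylation (Pd(dba)2, P(t-Bu)3, lithium enolate of methyl isobutyrate made with LiNCy2, toluene, rt) would give the methyl 2-aryl-2-methylpropanoate F8.
- Reduction with i-Bu2AlH at −78 °C would give the 2-aryl-2-methylpropanal F9.
- Wittig methylenation (Ph3P=CH2) would give the silyl-protected 1,1-dimethylallyl compound F10.
- Bu4NF would free the 1,1-dimethylallyl carbinol F11, which Dess–Martin oxidation would convert into 10.

**Step 13.** The rearrangement may stop after the first shift, through enolisation of 20 to the C6 reverse-prenyl phenol. Europium may instead be held by the O3/C4 carbonyl chelate, or the prenyl ether may ionise. The fallback moves the prenyl transfer to the aldehyde stage, where a single chelating carbonyl is present and isomers can be removed on a small molecule.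
- It sets out from 16 and comes back at 22.
- Claisen–Cope rearrangement of 16 (Eu(fod)3 in PhCl, or heat in N,N-diethylaniline) would give 2-bromo-6-hydroxy-4-(methoxymethoxy)-3-(3-methylbut-2-en-1-yl)benzaldehyde F12.
- MOMCl and i-Pr2NEt would give 2-bromo-4,6-bis(methoxymethoxy)-3-(3-methylbut-2-en-1-yl)benzaldehyde F13.
- Aldol addition of the enolate of 10 would give the prenylated aldol adduct F14, and Dess–Martin oxidation the prenylated bromo diketone F15.
- Copper-catalysed O-arylation as in step 12 would give the tetrakis(methoxymethyl) ether of the target F16.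
- Methanolic HCl as in step 14 would give 22.

**Step 10.** Addition between two crowded partners may be slow, and the aldolate may revert on warming, returning 10 and 16. The fallback replaces aldol addition and oxidation by a crossed Claisen C-acylation under soft enolisation.
- It sets out from 16 and comes back at 18, skipping 17.
- Chlorite oxidation (NaClO2, NaH2PO4, 2-methylbut-2-ene) would give 2-bromo-4-(methoxymethoxy)-6-[(3-methylbut-2-en-1-yl)oxy]benzoic acid F17.
- Coupling with 1H-benzotriazole (dicyclohexylcarbodiimide) would give the N-acylbenzotriazole F18.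
- The magnesium enolate of 10 (MgBr2·OEt2, i-Pr2NEt, CH2Cl2) should be C-acylated by F18 to give 18.

**Step 14.** Protonation of the prenyl alkene may lead to ring closure onto the 7-hydroxyl. Methanol or HCl may add to the chromene, or cleavage may stop short of completion. The fallback avoids Brønsted acid by exchanging the acetal ethers for silyl ethers.
- It sets out from 21 and comes back at 22.
- Et3SiOTf with 2,2'-bipyridyl in CH2Cl2 at 0 °C would give the tetrakis(triethylsilyl) ether of the target F19 (the free 5-hydroxyl is silylated as well).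
- Bu4NF buffered with AcOH in THF at 0 °C would then release 22.

## Further compounds

F1 | step 12 | 5-fluorobenzene-1,3-diol (purchased) | Oc1cc(O)cc(F)c1
F2 | step 12 | 2-fluoro-4,6-dihydroxybenzaldehyde | O=Cc1c(O)cc(O)cc1F
F3 | step 12 | 2-fluoro-6-hydroxy-4-(methoxymethoxy)benzaldehyde | O=Cc1c(O)cc(OCOC)cc1F
F4 | step 12 | 2-fluoro-4-(methoxymethoxy)-6-[(3-methylbut-2-en-1-yl)oxy]benzaldehyde | O=Cc1c(OCC=C(C)C)cc(OCOC)cc1F
F5 | step 12 | 3-{2-fluoro-4-(methoxymethoxy)-6-[(3-methylbut-2-en-1-yl)oxy]phenyl}-3-hydroxy-2-(methoxymethoxy)-1-[8-(methoxymethoxy)-2,2-dimethyl-6-(2-methylbut-3-en-2-yl)-2H-chromen-5-yl]propan-1-one (racemic diastereomer mixture) | OC(c1c(F)cc(OCOC)cc1OCC=C(C)C)C(OCOC)C(=O)c1c(C(C)(C)C=C)cc(OCOC)c2OC(C)(C)C=Cc12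
F6 | step 12 | 1-{2-fluoro-4-(methoxymethoxy)-6-[(3-methylbut-2-en-1-yl)oxy]phenyl}-2-(methoxymethoxy)-3-[8-(methoxymethoxy)-2,2-dimethyl-6-(2-methylbut-3-en-2-yl)-2H-chromen-5-yl]propane-1,3-dione (racemic, enolisable) | O=C(c1c(F)cc(OCOC)cc1OCC=C(C)C)C(OCOC)C(=O)c1c(C(C)(C)C=C)cc(OCOC)c2OC(C)(C)C=Cc12
F7 | step 6 | {1-[6-bromo-8-(methoxymethoxy)-2,2-dimethyl-2H-chromen-5-yl]-2-(methoxymethoxy)ethoxy}(tert-butyl)dimethylsilane (racemic) | CC(C)(C)[Si](C)(C)OC(COCOC)c1c(Br)cc(OCOC)c2OC(C)(C)C=Cc12
F8 | step 6 | methyl 2-{5-[1-{[tert-butyl(dimethyl)silyl]oxy}-2-(methoxymethoxy)ethyl]-8-(methoxymethoxy)-2,2-dimethyl-2H-chromen-6-yl}-2-methylpropanoate (racemic) | COC(=O)C(C)(C)c1cc(OCOC)c2OC(C)(C)C=Cc2c1C(COCOC)O[Si](C)(C)C(C)(C)C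
F9 | step 6 | 2-{5-[1-{[tert-butyl(dimethyl)silyl]oxy}-2-(methoxymethoxy)ethyl]-8-(methoxymethoxy)-2,2-dimethyl-2H-chromen-6-yl}-2-methylpropanal (racemic) | O=CC(C)(C)c1cc(OCOC)c2OC(C)(C)C=Cc2c1C(COCOC)O[Si](C)(C)C(C)(C)C
F10 | step 6 | tert-butyl{2-(methoxymethoxy)-1-[8-(methoxymethoxy)-2,2-dimethyl-6-(2-methylbut-3-en-2-yl)-2H-chromen-5-yl]ethoxy}dimethylsilane (racemic) | C=CC(C)(C)c1cc(OCOC)c2OC(C)(C)C=Cc2c1C(COCOC)O[Si](C)(C)C(C)(C)C
F11 | step 6 | 2-(methoxymethoxy)-1-[8-(methoxymethoxy)-2,2-dimethyl-6-(2-methylbut-3-en-2-yl)-2H-chromen-5-yl]ethan-1-ol (racemic) | C=CC(C)(C)c1cc(OCOC)c2OC(C)(C)C=Cc2c1C(O)COCOC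
F12 | step 13 | 2-bromo-6-hydroxy-4-(methoxymethoxy)-3-(3-methylbut-2-en-1-yl)benzaldehyde | O=Cc1c(O)cc(OCOC)c(CC=C(C)C)c1Br
F13 | step 13 | 2-bromo-4,6-bis(methoxymethoxy)-3-(3-methylbut-2-en-1-yl)benzaldehyde | O=Cc1c(OCOC)cc(OCOC)c(CC=C(C)C)c1Br
F14 | step 13 | 3-[2-bromo-4,6-bis(methoxymethoxy)-3-(3-methylbut-2-en-1-yl)phenyl]-3-hydroxy-2-(methoxymethoxy)-1-[8-(methoxymethoxy)-2,2-dimethyl-6-(2-methylbut-3-en-2-yl)-2H-chromen-5-yl]propan-1-one (racemic diastereomer mixture) | OC(c1c(Br)c(CC=C(C)C)c(OCOC)cc1OCOC)C(OCOC)C(=O)c1c(C(C)(C)C=C)cc(OCOC)c2OC(C)(C)C=Cc12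
F15 | step 13 | 1-[2-bromo-4,6-bis(methoxymethoxy)-3-(3-methylbut-2-en-1-yl)phenyl]-2-(methoxymethoxy)-3-[8-(methoxymethoxy)-2,2-dimethyl-6-(2-methylbut-3-en-2-yl)-2H-chromen-5-yl]propane-1,3-dione (racemic, enolisable) | O=C(c1c(Br)c(CC=C(C)C)c(OCOC)cc1OCOC)C(OCOC)C(=O)c1c(C(C)(C)C=C)cc(OCOC)c2OC(C)(C)C=Cc12
F16 | step 13 | 3,5,7-tris(methoxymethoxy)-2-[8-(methoxymethoxy)-2,2-dimethyl-6-(2-methylbut-3-en-2-yl)-2H-chromen-5-yl]-8-(3-methylbut-2-en-1-yl)-4H-chromen-4-one | C=CC(C)(C)c1cc(OCOC)c2c(c1-c1oc3c(CC=C(C)C)c(OCOC)cc(OCOC)c3c(=O)c1OCOC)C=CC(C)(C)O2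
F17 | step 10 | 2-bromo-4-(methoxymethoxy)-6-[(3-methylbut-2-en-1-yl)oxy]benzoic acid | O=C(O)c1c(OCC=C(C)C)cc(OCOC)cc1Br
F18 | step 10 | (1H-benzotriazol-1-yl){2-bromo-4-(methoxymethoxy)-6-[(3-methylbut-2-en-1-yl)oxy]phenyl}methanone | O=C(c1c(OCC=C(C)C)cc(OCOC)cc1Br)n1nnc2ccccc12
F19 | step 14 | 2-{2,2-dimethyl-6-(2-methylbut-3-en-2-yl)-8-[(triethylsilyl)oxy]-2H-chromen-5-yl}-8-(3-methylbut-2-en-1-yl)-3,5,7-tris[(triethylsilyl)oxy]-4H-chromen-4-one | C=CC(C)(C)c1cc(O[Si](CC)(CC)CC)c2c(c1-c1oc3c(CC=C(C)C)c(O[Si](CC)(CC)CC)cc(O[Si](CC)(CC)CC)c3c(=O)c1O[Si](CC)(CC)CC)C=CC(C)(C)O2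
A1 | alternative 1 | 2-(3,3-dimethylpent-4-en-1-yn-1-yl)-3,5,7-tris(methoxymethoxy)-8-(3-methylbut-2-en-1-yl)-4H-chromen-4-one | C=CC(C)(C)C#Cc1oc2c(CC=C(C)C)c(OCOC)cc(OCOC)c2c(=O)c1OCOC
A2 | alternative 1 | 8-(methoxymethoxy)-2,2-dimethyl-2H,5H-pyrano[4,3-b]pyran-5-one | O=C1OC=C(OCOC)C2=C1C=CC(C)(C)O2
A3 | alternative 1 | 3,5,7-tris(methoxymethoxy)-2-[8-(methoxymethoxy)-2,2-dimethyl-6-(2-methylbut-3-en-2-yl)-2H-chromen-5-yl]-8-(3-methylbut-2-en-1-yl)-4H-chromen-4-one | C=CC(C)(C)c1cc(OCOC)c2c(c1-c1oc3c(CC=C(C)C)c(OCOC)cc(OCOC)c3c(=O)c1OCOC)C=CC(C)(C)O2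
A4 | alternative 2 | 5,7-bis(methoxymethoxy)-8-(3-methylbut-2-en-1-yl)-4-oxo-4H-chromen-3-yl 2,3-bis(methoxymethoxy)-5-(2-methylbut-3-en-2-yl)-6-{[(trifluoromethyl)sulfonyl]oxy}benzoate | O=C(Oc1coc2c(CC=C(C)C)c(OCOC)cc(OCOC)c2c1=O)c1c(OCOC)c(OCOC)cc(C(C)(C)C=C)c1OS(=O)(=O)C(F)(F)F
A5 | alternative 2 | six-membered lactone joining the C2' carboxyl of ring B to O3 of the 5,7-bis(methoxymethoxy)-8-(3-methylbut-2-en-1-yl)chromone, C2–C1' bond in place, ring B carrying 3',4'-bis(methoxymethoxy) and 6'-(2-methylbut-3-en-2-yl) | O=C1Oc2c(oc3c(CC=C(C)C)c(OCOC)cc(OCOC)c3c2=O)-c2c(C(C)(C)C=C)cc(OCOC)c(OCOC)c12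
A6 | alternative 3 | 3,7-bis(methoxymethoxy)-2-{4-(methoxymethoxy)-2-(2-methylbut-3-en-2-yl)-5-[(2-methylbut-3-yn-2-yl)oxy]phenyl}-5-[(3-methylbut-2-en-1-yl)oxy]-4H-chromen-4-one | C=CC(C)(C)c1cc(OCOC)c(OC(C)(C)C#C)cc1-c1oc2cc(OCOC)cc(OCC=C(C)C)c2c(=O)c1OCOC
A7 | alternative 3 | 5-hydroxy-3,7-bis(methoxymethoxy)-2-[8-(methoxymethoxy)-2,2-dimethyl-6-(2-methylbut-3-en-2-yl)-2H-chromen-5-yl]-8-(3-methylbut-2-en-1-yl)-4H-chromen-4-one (identical with 21) | C=CC(C)(C)c1cc(OCOC)c2c(c1-c1oc3c(CC=C(C)C)c(OCOC)cc(O)c3c(=O)c1OCOC)C=CC(C)(C)O2
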